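**Plan**

1. Labdane numbering is used: ring A = C1–C5/C10, ring B = C5–C10, CO2H = C18 and CH3 = C19 on C4, exocyclic CH2 = C17 on C8, side chain C11–C16 on C9. Retrosynthesis: CO2H from CH2OSi; C3–H from C3–OH; then the ring bonds C4–C5 and C9–C10 are cut together, giving an acyclic (14S,15S)-epoxy triene that carries CH2SiMe3 (C17) on C8.
2. Enabling feature: in the trans-decalin the quaternary carbons C4 and C10 each lie next to an alkene-derived carbon (C5, C9), and the exocyclic C8=C17 methylene sits beside C9. This is the footprint of an epoxide-initiated cation–olefin cascade whose last cation (C8) is β to a silicon on C17.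
3. The polyene is cut at C7–C8 and C8–C17 (two Pd couplings on a 1,1-dibromoalkene, C8 coming from CBr4), at C8=C9 (dibromo-olefination) and at C6=C7 (Wittig). Both halves come from geranyl acetate.
4. Forward: the right half is made by allylic oxidation, Sharpless epoxidation, silylation and conversion into a 1,3-diene; the left half by oxidative cleavage and dibromo-olefination. Hydroboration/Suzuki and then Negishi coupling give the allylsilane; MeAlCl2 closes ring A and then ring B in one operation; C3 deoxygenation, desilylation and oxidation of C18 finish the route.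
5. Stereochemistry: the Sharpless epoxide is the only external source. C4 (inversion, (E)-CH2OSi equatorial), C5/C10 (anti addition, trans fusion) and C9 (allylsilane geometry, chair–chair) follow from it; the C13 alkene geometry is carried from geranyl acetate.

Key step: step 12

Remark on the chemistry: the SMILES places the carboxyl on C4 trans to the C10 methyl (4R, the 18-oic acid, carboxyl equatorial); the route is built for this isomer and not for its C4 epimer.

**Step 1**
Reactants: 1 geranyl acetate [(2E)-3,7-dimethylocta-2,6-dien-1-yl acetate]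
Product: 2 (2E,6E)-8-hydroxy-3,7-dimethylocta-2,6-dien-1-yl acetate
Conditions: SeO2 (cat.), t-BuOOH (70% aq.), salicylic acid (cat.), CH2Cl2, rt
Reagents that add atoms: tert-butyl hydroperoxide, CC(C)(C)OO (oxygen relayed through SeO2, O=[Se]=O)
Why: Riley-type allylic oxidation (ene reaction then [2,3]-sigmatropic shift) attacks the (E)-methyl group of the electron-richer terminal alkene, the C2 alkene being deactivated by its allylic acetate, so the new hydroxymethyl group is trans to the chain.

**Step 2**
Reactants: 2 (2E,6E)-8-hydroxy-3,7-dimethylocta-2,6-dien-1-yl acetate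
Product: 3 (2E)-5-[(2S,3S)-3-(hydroxymethyl)-3-methyloxiran-2-yl]-3-methylpent-2-en-1-yl acetate
Conditions: Ti(OiPr)4 (10 mol %), L-(+)-diethyl tartrate (12 mol %), t-BuOOH (in decane), 4 Å molecular sieves, CH2Cl2, −20 °C
Reagents that add atoms: tert-butyl hydroperoxide, CC(C)(C)OO
Why: Sharpless asymmetric epoxidation of the (E)-2-methyl allylic alcohol with the titanium/L-(+)-tartrate catalyst delivers oxygen to a single alkene face and fixes both epoxide carbons as S, while the other alkene, which has no free allylic hydroxyl, is left alone.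

**Step 3**
Reactants: 3 (2E)-5-[(2S,3S)-3-(hydroxymethyl)-3-methyloxiran-2-yl]-3-methylpent-2-en-1-yl acetate
Product: 4 (2E)-5-[(2S,3S)-3-({[tert-butyl(dimethyl)silyl]oxy}methyl)-3-methyloxiran-2-yl]-3-methylpent-2-en-1-yl acetate
Conditions: TBSCl, imidazole, DMF, 0 °C to rt
Reagents that add atoms: tert-butyldimethylsilyl chloride, CC(C)(C)[Si](C)(C)Cl
Why: Imidazole-promoted silylation of the only free (primary) hydroxyl gives a robust, non-participating ether that blocks chelation and Payne-type migration in later steps.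

**Step 4**
Reactants: 4 (2E)-5-[(2S,3S)-3-({[tert-butyl(dimethyl)silyl]oxy}methyl)-3-methyloxiran-2-yl]-3-methylpent-2-en-1-yl acetate
Product: 5 (2E)-5-[(2S,3S)-3-({[tert-butyl(dimethyl)silyl]oxy}methyl)-3-methyloxiran-2-yl]-3-methylpent-2-en-1-ol
Conditions: K2CO3 (cat.), MeOH, 0 °C
Reagents that add atoms: none
Why: Base-catalysed transesterification removes the acetate under conditions that leave the epoxide and the silyl ether untouched.

**Step 5**
Reactants: 5 (2E)-5-[(2S,3S)-3-({[tert-butyl(dimethyl)silyl]oxy}methyl)-3-methyloxiran-2-yl]-3-methylpent-2-en-1-ol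
Product: 6 (2E)-5-[(2S,3S)-3-({[tert-butyl(dimethyl)silyl]oxy}methyl)-3-methyloxiran-2-yl]-3-methylpent-2-enal
Conditions: activated MnO2 (excess), CH2Cl2, rt
Reagents that add atoms: none
Why: MnO2 oxidizes the allylic alcohol to the (E)-enal without over-oxidation and without touching the epoxide or moving the alkene.

**Step 6**
Reactants: 6 (2E)-5-[(2S,3S)-3-({[tert-butyl(dimethyl)silyl]oxy}methyl)-3-methyloxiran-2-yl]-3-methylpent-2-enal
Product: 7 tert-butyl(dimethyl){[(2S,3S)-2-methyl-3-[(3E)-3-methylhexa-3,5-dien-1-yl]oxiran-2-yl]methoxy}silane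
Conditions: Ph3PCH3Br, n-BuLi, THF, −78 to 0 °C
Reagents that add atoms: methyltriphenylphosphonium bromide, C[P+](c1ccccc1)(c1ccccc1)c1ccccc1.[Br-]
Why: Wittig methylenation of the enal at low temperature adds the one carbon (C7) that turns the allylic terminus into a terminal 1,3-diene with the trisubstituted (E)-alkene retained.

**Step 7**
Reactants: 1 geranyl acetate
Product: 8 (2E)-6,7-epoxy-3,7-dimethyloct-2-en-1-yl acetate (racemic)
Conditions: mCPBA (1.05 equiv), CH2Cl2, −20 to 0 °C
Reagents that add atoms: 3-chloroperoxybenzoic acid, OOC(=O)c1cccc(Cl)c1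
Why: Prilezhaev epoxidation is selective for the electron-richer terminal trisubstituted alkene over the one deactivated by the allylic acetate; the new stereocentre is irrelevant because it is destroyed in step 8.

**Step 8**
Reactants: 8 (2E)-6,7-epoxy-3,7-dimethyloct-2-en-1-yl acetate
Product: 10 (2E)-3-methyl-6-oxohex-2-en-1-yl acetate, via glycol 9 (not isolated)
Conditions: H5IO6, THF/H2O, 0 °C to rt
Reagents that add atoms: none
Why: Periodic acid first hydrolyses the epoxide (water opens the tertiary carbon) and then cleaves the glycol (Malaprade reaction), releasing acetone and the aldehyde that will become C9.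

**Step 9**
Reactants: 10 (2E)-3-methyl-6-oxohex-2-en-1-yl acetate
Product: 11 (2E)-7,7-dibromo-3-methylhepta-2,6-dien-1-yl acetate
Conditions: CBr4, PPh3, CH2Cl2, 0 °C
Reagents that add atoms: carbon tetrabromide, BrC(Br)(Br)Br
Why: Ramirez dibromo-olefination (first stage of the Corey–Fuchs sequence) converts the aldehyde into the 1,1-dibromoalkene, whose new carbon becomes C8 and whose two C–Br bonds differ sterically.

**Step 10**
Reactants: 7 tert-butyl(dimethyl){[(2S,3S)-2-methyl-3-[(3E)-3-methylhexa-3,5-dien-1-yl]oxiran-2-yl]methoxy}silane; 11 (2E)-7,7-dibromo-3-methylhepta-2,6-dien-1-yl acetate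
Product: 13 (2E,6Z,10E,14S,15S)-7-bromo-16-{[tert-butyl(dimethyl)silyl]oxy}-14,15-epoxy-3,11,15-trimethylhexadeca-2,6,10-trien-1-yl acetate, via B-alkyl-9-BBN borane 12 (not isolated)
Conditions: 9-BBN, THF, 0 °C to rt; then 11, Pd(dppf)Cl2 [dppf = 1,1′-bis(diphenylphosphino)ferrocene] (5 mol %), Ph3As, Cs2CO3 (aq.), DMF/THF, rt
Reagents that add atoms: none
Why: 9-BBN adds anti-Markovnikov to the terminal vinyl group of the diene only, and in the B-alkyl Suzuki–Miyaura coupling zerovalent palladium inserts into the less hindered C–Br bond trans to the chain, so the alkyl group enters trans to C11 and the remaining bromine is cis ((Z)-bromoalkene).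

**Step 11**
Reactants: 13 (2E,6Z,10E,14S,15S)-7-bromo-16-{[tert-butyl(dimethyl)silyl]oxy}-14,15-epoxy-3,11,15-trimethylhexadeca-2,6,10-trien-1-yl acetate
Product: 14 (2E,6Z,10E,14S,15S)-16-{[tert-butyl(dimethyl)silyl]oxy}-14,15-epoxy-3,11,15-trimethyl-7-[(trimethylsilyl)methyl]hexadeca-2,6,10-trien-1-yl acetate
Conditions: Me3SiCH2MgCl, ZnCl2, THF, 0 °C; then 13, Pd(P(t-Bu)3)2 (5 mol %), THF, rt
Reagents that add atoms: (trimethylsilyl)methylmagnesium chloride, C[Si](C)(C)C[Mg]Cl
Why: Negishi coupling of the alkenyl bromide with the (trimethylsilyl)methylzinc reagent proceeds with retention of alkene geometry and tolerates the acetate and the epoxide, giving the allylsilane with CH2SiMe3 cis to C11.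

**Step 12**
Reactants: 14 (2E,6Z,10E,14S,15S)-16-{[tert-butyl(dimethyl)silyl]oxy}-14,15-epoxy-3,11,15-trimethyl-7-[(trimethylsilyl)methyl]hexadeca-2,6,10-trien-1-yl acetate
Product: 15 (3S,4R,5R,9S,10R)-18-{[tert-butyl(dimethyl)silyl]oxy}-3-hydroxylabda-8(17),13E-dien-15-yl acetate (trans-decalin; 3β-OH equatorial; CH2OSi on C4 equatorial, CH3 on C4 axial and cis to the C10 methyl; side chain on C9 equatorial)
Conditions: MeAlCl2 (2.5 equiv), CH2Cl2, −78 °C; aqueous NaHCO3/Rochelle salt work-up
Reagents that add atoms: none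
Why: MeAlCl2 coordinates the epoxide oxygen and the C4–O bond ionizes with backside participation of the C5=C10 π bond, the developing C10 cation is trapped by C9 (the γ-carbon of the allylsilane), and the β-silyl cation at C8 loses Me3Si to chloride to leave the exocyclic C8=C17 alkene; the closest known reaction type is the epoxide-initiated, allylsilane-terminated cation–olefin polycyclization used for 3-hydroxy-drimane and -labdane skeletons. Ring A closes in a 6-endo mode (both epoxide carbons C3/C4 and both alkene carbons C5/C10 end up in the ring) and ring B closes 6-endo-trig on the C8=C9 alkene. C4 is set by inversion at the epoxide carbon, its (E)-CH2OSi group being anti to C2 and therefore equatorial and its methyl axial; C5 and C10 arise by anti addition across the (E)-C5=C10 alkene in a chair, which gives the trans ring fusion; C9 follows from the allylsilane geometry (C7 trans to C11), which puts the side chain equatorial in the second chair; C3 keeps the epoxide configuration. The absolute sense of the whole fold is dictated by the (14S,15S)-epoxide, because the C4–C5 bond must form anti to the departing oxygen. The step needs C–C bond formation to outrun hydride shift at the opened epoxide (secured by the 1,5-relationship of C4 to the C5=C10 alkene and by low temperature), a clean stop after ring B with a single alkene regioisomer (secured by the β-effect of silicon), and no participation of the C13=C14 alkene (secured by its inductive deactivation through the allylic acetate and by fast desilylation).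

**Step 13**
Reactants: 15 (3S,4R,5R,9S,10R)-18-{[tert-butyl(dimethyl)silyl]oxy}-3-hydroxylabda-8(17),13E-dien-15-yl acetate
Product: 16 (3S,4R,5R,9S,10R)-18-{[tert-butyl(dimethyl)silyl]oxy}-3-[(1H-imidazol-1-ylcarbonothioyl)oxy]labda-8(17),13E-dien-15-yl acetate
Conditions: 1,1′-thiocarbonyldiimidazole, DMAP (cat.), ClCH2CH2Cl, 70 °C
Reagents that add atoms: 1,1′-thiocarbonyldiimidazole, S=C(n1ccnc1)n1ccnc1
Why: Acyl transfer from thiocarbonyldiimidazole to the single free, equatorial secondary hydroxyl gives the thiocarbonyl derivative needed for radical deoxygenation.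

**Step 14**
Reactants: 16 (3S,4R,5R,9S,10R)-18-{[tert-butyl(dimethyl)silyl]oxy}-3-[(1H-imidazol-1-ylcarbonothioyl)oxy]labda-8(17),13E-dien-15-yl acetate
Product: 17 (4R,5R,9S,10R)-18-{[tert-butyl(dimethyl)silyl]oxy}labda-8(17),13E-dien-15-yl acetate
Conditions: Bu3SnH, AIBN (cat.), toluene, 100 °C
Reagents that add atoms: none
Why: Barton–McCombie deoxygenation: the stannyl radical adds to C=S, the C3–O bond fragments to a secondary radical that abstracts hydrogen from Bu3SnH, and the alkenes and the acetate are spectators.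

**Step 15**
Reactants: 17 (4R,5R,9S,10R)-18-{[tert-butyl(dimethyl)silyl]oxy}labda-8(17),13E-dien-15-yl acetate
Product: 18 (4R,5R,9S,10R)-18-hydroxylabda-8(17),13E-dien-15-yl acetate
Conditions: HF·pyridine, pyridine, THF, 0 °C to rt
Reagents that add atoms: none
Why: Fluoride cleaves the Si–O bond of the primary silyl ether while the acetate and both alkenes survive the buffered medium.

**Step 16**
Reactants: 18 (4R,5R,9S,10R)-18-hydroxylabda-8(17),13E-dien-15-yl acetate
Product: 19 (4R,5R,9S,10R)-18-oxolabda-8(17),13E-dien-15-yl acetate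
Conditions: Dess–Martin periodinane, CH2Cl2, 0 °C to rt
Reagents that add atoms: none
Why: Dess–Martin oxidation converts the neopentylic primary alcohol into the aldehyde under neutral conditions, and no epimerizable centre is involved because C4 is quaternary.

**Step 17**
Reactants: 19 (4R,5R,9S,10R)-18-oxolabda-8(17),13E-dien-15-yl acetate
Product: 20 (4R,5R,9S,10R)-15-acetoxylabda-8(17),13E-dien-18-oic acid [(1R,4aR,5S,8aR)-5-[(3E)-5-acetoxy-3-methylpent-3-en-1-yl]-1,4a-dimethyl-6-methylidenedecahydronaphthalene-1-carboxylic acid]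
Conditions: NaClO2, NaH2PO4, 2-methyl-2-butene, t-BuOH/H2O, 0 °C to rt
Reagents that add atoms: sodium chlorite, [Na+].[O-]Cl=O
Why: Pinnick oxidation converts the hindered aldehyde into the acid through its chlorite adduct, 2-methyl-2-butene scavenging HOCl so that the two alkenes are not chlorinated.

**Compound list**

1 | geranyl acetate, (2E)-3,7-dimethylocta-2,6-dien-1-yl acetate | CC(C)=CCC/C(C)=C/COC(C)=O | starting material
2 | (2E,6E)-8-hydroxy-3,7-dimethylocta-2,6-dien-1-yl acetate | OC/C(C)=C/CC/C(C)=C/COC(C)=O | intermediate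
3 | (2E)-5-[(2S,3S)-3-(hydroxymethyl)-3-methyloxiran-2-yl]-3-methylpent-2-en-1-yl acetate | CC(=O)OC/C=C(\C)CC[C@@H]1O[C@@]1(C)CO | intermediate
4 | (2E)-5-[(2S,3S)-3-({[tert-butyl(dimethyl)silyl]oxy}methyl)-3-methyloxiran-2-yl]-3-methylpent-2-en-1-yl acetate | CC(=O)OC/C=C(\C)CC[C@@H]1O[C@@]1(C)CO[Si](C)(C)C(C)(C)C | intermediate
5 | (2E)-5-[(2S,3S)-3-({[tert-butyl(dimethyl)silyl]oxy}methyl)-3-methyloxiran-2-yl]-3-methylpent-2-en-1-ol | OC/C=C(\C)CC[C@@H]1O[C@@]1(C)CO[Si](C)(C)C(C)(C)C | intermediate
6 | (2E)-5-[(2S,3S)-3-({[tert-butyl(dimethyl)silyl]oxy}methyl)-3-methyloxiran-2-yl]-3-methylpent-2-enal | O=C/C=C(\C)CC[C@@H]1O[C@@]1(C)CO[Si](C)(C)C(C)(C)C | intermediate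
7 | tert-butyl(dimethyl){[(2S,3S)-2-methyl-3-[(3E)-3-methylhexa-3,5-dien-1-yl]oxiran-2-yl]methoxy}silane | C=C/C=C(\C)CC[C@@H]1O[C@@]1(C)CO[Si](C)(C)C(C)(C)C | intermediate
8 | (2E)-6,7-epoxy-3,7-dimethyloct-2-en-1-yl acetate (racemic) | CC(=O)OC/C=C(\C)CCC1OC1(C)C | intermediate
9 | (2E)-6,7-dihydroxy-3,7-dimethyloct-2-en-1-yl acetate (racemic glycol) | CC(=O)OC/C=C(\C)CCC(O)C(C)(C)O | intermediate (not isolated)
10 | (2E)-3-methyl-6-oxohex-2-en-1-yl acetate | CC(=O)OC/C=C(\C)CCC=O | intermediate
11 | (2E)-7,7-dibromo-3-methylhepta-2,6-dien-1-yl acetate | CC(=O)OC/C=C(\C)CCC=C(Br)Br | intermediate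
12 | 9-[(3E)-6-{(2S,3S)-3-({[tert-butyl(dimethyl)silyl]oxy}methyl)-3-methyloxiran-2-yl}-4-methylhex-3-en-1-yl]-9-borabicyclo[3.3.1]nonane | B1(C2CCCC1CCC2)CC/C=C(\C)CC[C@@H]3O[C@@]3(C)CO[Si](C)(C)C(C)(C)C | intermediate (not isolated)
13 | (2E,6Z,10E,14S,15S)-7-bromo-16-{[tert-butyl(dimethyl)silyl]oxy}-14,15-epoxy-3,11,15-trimethylhexadeca-2,6,10-trien-1-yl acetate | CC(=O)OC/C=C(\C)CC/C=C(\Br)CC/C=C(\C)CC[C@@H]1O[C@@]1(C)CO[Si](C)(C)C(C)(C)C | intermediate
14 | (2E,6Z,10E,14S,15S)-16-{[tert-butyl(dimethyl)silyl]oxy}-14,15-epoxy-3,11,15-trimethyl-7-[(trimethylsilyl)methyl]hexadeca-2,6,10-trien-1-yl acetate | CC(=O)OC/C=C(\C)CC/C=C(\C[Si](C)(C)C)CC/C=C(\C)CC[C@@H]1O[C@@]1(C)CO[Si](C)(C)C(C)(C)C | intermediate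
15 | (3S,4R,5R,9S,10R)-18-{[tert-butyl(dimethyl)silyl]oxy}-3-hydroxylabda-8(17),13E-dien-15-yl acetate | C=C1CC[C@@H]2[C@](C)(CC[C@H](O)[C@@]2(C)CO[Si](C)(C)C(C)(C)C)[C@H]1CC/C(C)=C/COC(C)=O | intermediate
16 | (3S,4R,5R,9S,10R)-18-{[tert-butyl(dimethyl)silyl]oxy}-3-[(1H-imidazol-1-ylcarbonothioyl)oxy]labda-8(17),13E-dien-15-yl acetate | C=C1CC[C@@H]2[C@](C)(CC[C@H](OC(=S)n3ccnc3)[C@@]2(C)CO[Si](C)(C)C(C)(C)C)[C@H]1CC/C(C)=C/COC(C)=O | intermediate
17 | (4R,5R,9S,10R)-18-{[tert-butyl(dimethyl)silyl]oxy}labda-8(17),13E-dien-15-yl acetate | C=C1CC[C@@H]2[C@](C)(CCC[C@@]2(C)CO[Si](C)(C)C(C)(C)C)[C@H]1CC/C(C)=C/COC(C)=O | intermediate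
18 | (4R,5R,9S,10R)-18-hydroxylabda-8(17),13E-dien-15-yl acetate | C=C1CC[C@@H]2[C@](C)(CCC[C@@]2(C)CO)[C@H]1CC/C(C)=C/COC(C)=O | intermediate
19 | (4R,5R,9S,10R)-18-oxolabda-8(17),13E-dien-15-yl acetate | C=C1CC[C@@H]2[C@](C)(CCC[C@@]2(C)C=O)[C@H]1CC/C(C)=C/COC(C)=O | intermediate
20 | (4R,5R,9S,10R)-15-acetoxylabda-8(17),13E-dien-18-oic acid | C=C1CC[C@@H]2[C@](C)(CCC[C@@]2(C)C(=O)O)[C@H]1CC/C(C)=C/COC(C)=O | target

**Count and risks**

Total step count: 17. Longest linear sequence: 14 (steps 1–6 and 10–17); the second branch (steps 7–9) joins at step 10.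

The three steps most likely to fail:

Step 12. What may go wrong: protodesilylation of the allylsilane by adventitious acid before the cascade reaches it, premature proton loss after closure of ring A, or a hydride shift at the ionizing epoxide. Fallback: take silicon out of the termination. The fallback sets out from 13 (so step 11 is not needed) and ends the same epoxide-initiated cascade on the 2-bromoalkene (halo-olefin termination). With MeAlCl2 in CH2Cl2 at −78 °C the C10 cation is attacked by C9, and the α-bromo cation at C8 is captured by chloride to give the geminal bromo chloride F1 (mixture at C8). Aqueous AgNO3 hydrolyses F1 to the 8-oxo-17-nor compound F2, in which the side chain on C9 is equatorial (chair-derived, and the thermodynamic position next to the ketone). Takai–Lombardo methylenation of F2 (Zn, CH2Br2, TiCl4, THF) installs C17 and returns to the route at 15.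

Step 10. What may go wrong: loss of site selectivity between the two C–Br bonds (double coupling, or coupling at the cis bromine), slow transmetalation of the borate, or ionization of the allylic acetate by zerovalent palladium. Fallback: replace the one-pot borane coupling by alkylation with a discrete organozinc, the reaction type with the closest precedent for trans-selective monoalkylation of 1,1-dibromoalkenes. The fallback sets out from borane 12, which is iodinated (I2, NaOMe, THF/MeOH, 0 °C) to the primary iodide F3. Zinc insertion (Zn, LiCl, THF) gives the alkylzinc iodide F4. Negishi coupling of F4 with 11 (Pd(DPEphos)Cl2 [DPEphos = bis(2-diphenylphosphinophenyl) ether], THF, 0 °C to rt) returns to the route at 13.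

Step 14. What may go wrong: an inefficient radical chain at the hindered C3 position (return of the alcohol, or addition of the stannyl radical to the exocyclic alkene). Fallback: remove the oxygen at the ketone level instead. The fallback sets out from 15. Dess–Martin oxidation gives the 3-ketone F5, and condensation with tosylhydrazine (EtOH, 60 °C) gives the tosylhydrazone F6. Reduction with catecholborane (CHCl3, 0 °C) and then NaOAc·3H2O (loss of sulfinate and N2 from the diazene) gives 17, where the route is rejoined.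

**Further compounds**

F1 | step 12 | (3S,4R,5R,9S,10R)-8-bromo-8-chloro-18-{[tert-butyl(dimethyl)silyl]oxy}-3-hydroxy-17-norlabd-13E-en-15-yl acetate (mixture at C8) | ClC1(Br)CC[C@@H]2[C@](C)(CC[C@H](O)[C@@]2(C)CO[Si](C)(C)C(C)(C)C)[C@H]1CC/C(C)=C/COC(C)=O
F2 | step 12 | 18-{[tert-butyl(dimethyl)silyl]oxy}-3β-hydroxy-8-oxo-17-norlabd-13E-en-15-yl acetate (8-oxo-17-nor analogue of 15) | O=C1CC[C@@H]2[C@](C)(CC[C@H](O)[C@@]2(C)CO[Si](C)(C)C(C)(C)C)[C@H]1CC/C(C)=C/COC(C)=O
F3 | step 10 | tert-butyl{[(2S,3S)-3-[(3E)-6-iodo-3-methylhex-3-en-1-yl]-2-methyloxiran-2-yl]methoxy}dimethylsilane | ICC/C=C(\C)CC[C@@H]1O[C@@]1(C)CO[Si](C)(C)C(C)(C)C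
F4 | step 10 | [(3E)-6-{(2S,3S)-3-({[tert-butyl(dimethyl)silyl]oxy}methyl)-3-methyloxiran-2-yl}-4-methylhex-3-en-1-yl]zinc iodide | I[Zn]CC/C=C(\C)CC[C@@H]1O[C@@]1(C)CO[Si](C)(C)C(C)(C)C
F5 | step 14 | (4R,5R,9S,10R)-18-{[tert-butyl(dimethyl)silyl]oxy}-3-oxolabda-8(17),13E-dien-15-yl acetate | C=C1CC[C@@H]2[C@](C)(CCC(=O)[C@@]2(C)CO[Si](C)(C)C(C)(C)C)[C@H]1CC/C(C)=C/COC(C)=O
F6 | step 14 | (4R,5R,9S,10R)-18-{[tert-butyl(dimethyl)silyl]oxy}-3-[(4-methylphenyl)sulfonylhydrazinylidene]labda-8(17),13E-dien-15-yl acetate | C=C1CC[C@@H]2[C@](C)(CCC(=NNS(=O)(=O)c3ccc(C)cc3)[C@@]2(C)CO[Si](C)(C)C(C)(C)C)[C@H]1CC/C(C)=C/COC(C)=O
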